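3 questions stand for this flask, whose c(second nucleophile) of 0.200 M lies below that of both earlier runs, with the same charges of starting material and first nucleophile.

in all of them: starting material 0.050 M
- north-west: first nucleophile 0.030 M (fed, over 4.0 min); second nucleophile 0.28 M; run made earlier; the fed solution adds 0.10 times the starting volume
- south-west: first nucleophile 0.030 M (fed, over 4.0 min); second nucleophile 0.44 M; run made earlier; the fed solution adds 0.10 times the starting volume
- flask: first nucleophile 0.0300 M (fed, over 4.0 min); second nucleophile 0.200 M; the fed solution adds 0.10 times the starting volume; time 20 min

| run | time / min | target / % |
|---|---|---|
| north-west | 2.50 | 12.5 |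
| north-west | 4.00 | 18.8 |
| north-west | 5.00 | 23.3 |
| north-west | 8.00 | 25.1 |
| north-west | 12.0 | 25.6 |
| north-west | 15.0 | 24.1 |
| north-west | 25.0 | 22.1 |
| south-west | 2.50 | 7.3 |
| south-west | 4.00 | 13.9 |
| south-west | 5.00 | 16.8 |
| south-west | 8.00 | 19.1 |
| south-west | 12.0 | 19.4 |
| south-west | 15.0 | 18.8 |
| south-west | 25.0 | 14.6 |

(each reading ± 1 percentage point)

- when, up to 20 min, the flask holds most target
- the amount of target, in percent of the starting material charged, at that time
- the first time at which target reaches 22 %, in the same percent, in min

- every charge counts on the volume at the start, and the solution that is fed holds the whole dose
- a reading or a percentage of target counts all its forms, free or not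

Two chemists argue from the peak readings, 25.6 % at c(second nucleophile) = 0.28 M and 19.4 % at 0.44 M. The first chemist holds that the peak falls in a straight line with c(second nucleophile), so carrying that line down to 0.200 M gives 28.7 %.

The second chemist answers that the two nucleophiles compete. If they do, the share reaching target is one rate over a sum of rates, and with first nucleophile held the reciprocal of that share climbs straight with c(second nucleophile); she takes the peak reading as that share. She therefore carries the reciprocal slope, the rise of one over the peak fraction per unit of c(second nucleophile), as read from the two peak readings: 7.80 /M. From the north-west reading it gives 30.5 %, which is 1.8 percentage points above his value, against a scatter of 1 point on each reading.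

The forecast takes her side of the argument, with the most target at 11 min, an amount of 30 %, and the level reached at 3.9 min: “Plotting 1/yield against second-nucleophile concentration and extrapolating to 0.20 M gives about 32%, or a peak near 30% after decay.” Its line runs through peaks corrected for decay, hers through the raw readings.

The flask holds most target at 10.4 min, 30.9 % with crystals counted in, and reaches 22 % at 4.10 min, so the forecast stands within its margins.

    starting material ⇌ intermediate (K = 0.0170, k = 0.380 /min)
    first nucleophile + intermediate → target (k = 2500 /M/min)
    second nucleophile + intermediate → other capture product (k = 190 /M/min)
    target ⇌ isomer of the product (K = 1.00, k = 0.0540 /min)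
    crystals ⇌ target, rate k5*(cs5 - [target]) while solid is left; crystals form when [target] > cs5 (solubility = 11.0 mM, k = 2.10 /min)
    second nucleophile ⇌ dormant form (K = 3.10, k = 0.0380 /min)

Her value lies 0.40 points below the flask's and his 2.2 points below. His line keeps the range between the two runs, where midway the lines part by 0.43 points. At 10.4 min this flask holds 54.1 % of the starting material as other capture product. For a neighbour flask charged with 0.50 M of second nucleophile, the reciprocal slope carried up from the south-west reading gives 17.8 %, and that flask peaks at 19.0 %.

The data come from a simulation for substances that don't exist; noise was put on by code.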